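The runs come from a simulation for substances that don't exist.

The target left over late in these runs answers your request for a quick number: your hunch is that it takes the whole mechanism, but I think one ratio gets there.

| flask | starting material | reagent | initiator | remark | time |
|---|---|---|---|---|---|
| eta | 0.010 M | 1.2 equiv | 1.1 mol% | run made earlier |  |
| gamma | 0.015 M | 1.2 equiv | 1.1 mol% | run made earlier |  |
| alpha | 0.020 M | 1.8 equiv | 1.1 mol% | run made earlier |  |
| flask | 0.020 M | 1.20 equiv | 1.1 mol% |  | 15 d |

- eta (time / d: target / %, starting material / %): 0.167: 25.7, 70.8; 0.333: 40.9, 49.7; 0.625: 52.4, 28.1; 1.25: 48.6, 8.3; 3.00: 14.0, 0; 6.00: 2.8, 1.4; 12.0: 0, 0.2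
- gamma (time / d: target / %, starting material / %): 0.167: 31.2, 65.0; 0.333: 50.4, 43.1; 0.625: 59.3, 19.5; 1.25: 49.6, 3.3; 3.00: 15.0, 1.1; 6.00: 0.2, 0; 12.0: 0, 0
- alpha (time / d: target / %, starting material / %): 0.167: 43.7, 53.2; 0.500: 69.3, 13.3; 1.25: 48.0, 0; 4.00: 5.2, 0; 12.0: 0, 0

(standard deviation of a reading: 1 percentage point)

1. when, up to 15 d, the flask holds most target
2. the amount of target, in percent of the starting material charged, at that time
3. earliest time at which at least nineteen twentieths of that best amount are there, in d
4. latest time at which they still are, in d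



I start from the leftover target in the alpha run: with starting material read at 0% at 1.25 d, target falls from 48.0% to 5.2% by 4.00 d, which is a first-order loss constant k_loss of 0.808 d⁻¹, and I take it over unchanged. The making constant k_make comes from the starting material at 0.625 d: 2.03 d⁻¹ in eta and 2.62 d⁻¹ in gamma, both at the flask's equivalents. So between eta and gamma k_make grows as [starting material] to the power 0.624, and I carry that on to 3.13 d⁻¹ for the flask.

The quantity I carry is the loss ratio ρ = k_loss/k_make, the selectivity factor of the two steps, here 0.258. Loss is slower than making, so I reckon only the correction. The peak of two first-order steps is ρ^(ρ/(1−ρ)), which for the flask leaves 62.4% as target and costs 37.6%. It comes at −ln ρ/(k_make−k_loss) = 0.583 d, far earlier than the 15 d allowed. Near its top the curve bends with k_make·k_loss, so a drop of 5% of the peak lies about 0.199 d to either side, from 0.384 d to 0.782 d.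

The forecast, whose peak “sits sensibly between gamma” and alpha, says 62% at 0.61 d, open from 0.43 d to 0.86 d. The flask gives 62.8% at 0.632 d, open from 0.443 d to 0.870 d, so my height holds and my times run early, the peak by 0.0490 d.

    starting material + initiating radical ⇌ chain carrier (K = 1.60 × 10⁵ M⁻¹, k = 80000 M⁻¹ min⁻¹)
    initiator → 2 initiating radical (k = 5.56 × 10⁻⁴ min⁻¹)
    reagent + chain carrier → target + initiating radical (k = 2.86 × 10⁵ M⁻¹ min⁻¹)
    target → over-reaction product (k = 5.28 × 10⁻⁴ min⁻¹)
    2 initiating radical → ended chains B (k = 1.00 × 10⁶ M⁻¹ s⁻¹)
    2 chain carrier → ended chains A (k = 4.00 × 10⁷ M⁻¹ s⁻¹)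

The flask's own numbers, a target half-life of 0.91 d by its passing into over-reaction product alone and 14.8% of starting material at 0.632 d, make k_make 3.03 d⁻¹ and ρ 0.251, and the same power gives 62.9%. A neighbour flask holds 0.050 M of starting material at the same equivalents. My power of [starting material] lifts k_make to 5.54 d⁻¹, ρ falls to 0.146, and the peak comes to 72.0%. That neighbour flask reaches 72.0% of target.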